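## Structural features

The target 23 is a 3-methyl-1H-isochromen-1-one in which an enol-lactone ring (C1, O2, C3, C4, C4a, C8a) is fused to a benzenoid ring B (C4a, C5, C6, C7, C8, C8a). Ring B carries a free hydroxyl at C6, a methoxy group at C8 and, at C5, a methylene bridge to a second benzene, ring A. Ring A is tetrasubstituted: A1 holds the bridge, A2 a methoxy group, A4 a free hydroxyl and A6 a methoxymethyl group, with A3 and A5 unsubstituted. The molecule has no stereocentre; the only stereogenic carbon met on the way is the enolisable methine of the open-chain precursor, which is flattened on aromatisation, so no neighbouring stereocentres have to be related. The fragile groups are the enol lactone (opened by hydroxide or alkoxide, C3=C4 reducible), the benzylic methyl ether on A6, the electron-rich diarylmethane, and four phenolic oxygens of which two must end free (C6, A4) and two methylated (C8, A2). The real difficulty is ring B: five of its six carbons are substituted, the arylmethyl group must sit at C5 and not at C7 (which electrophilic benzylation of a 6,8-dioxygenated isocoumarin could not distinguish cleanly), and each oxygen pair must be differentiated. Ring B has oxygen at C6 and C8 and carbon at C4a, C5 and C8a, which is the pattern of a pentaketide chain folded so that C8a bonds to C4a. The key step uses this: a linear chain that already carries the ring A benzyl group on the future C5, and an acetonide-masked carboxyl (a dioxinone) at the future C1, is closed by an aldol between C8a and C4a, so the position of every ring B substituent follows from the order of atoms in the chain.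

## Logic of the disconnections

**23 ⇒ 22.** The two O–CH2Ph bonds (at A4–O and C6–O) are cut last. Both free phenols are thereby carried as one kind of ether through all basic and acidic steps, and a single neutral step releases them. The forward step must leave C3=C4 and the A6 methoxymethyl group untouched.

**22 ⇒ 21.** The C8 O–CH3 bond is cut. In 21 the C8 hydroxyl is the only free phenol, so no selectivity is asked of the methylation; it only has to overcome the hydrogen bond to the lactone carbonyl without opening the lactone.

**21 ⇒ 19 (through 20).** The lactone bond O2–C1 is cut, C3=O is returned to its ketal, and C1 with the C8 oxygen is returned to the acetonide. This removes the enol lactone from all earlier steps and keeps the C8 oxygen masked while the C6 oxygen is protected. The forward step needs acid that unmasks the ketone and lets its enol oxygen, not its carbon, acylate.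

**19 ⇒ 18.** The C6 O–CH2Ph bond is cut. In 18 this is the only free hydroxyl, which is what makes the later C6/C8 distinction automatic.

**18 ⇒ 16 (through 17).** The ring bond C8a–C4a is cut, opening ring B to a chain in which C8a is the dioxinone α carbon and C4a a ketone carbon. This is the largest simplification: a penta-substituted benzene becomes an acyclic triketone equivalent. The forward step needs a mild base and a chain in which only one carbonyl can be reached through a six-membered transition state.

**16 ⇒ 13 + 15.** The bond between the future C5 and the future C4a is cut (Claisen retron). The ring A benzyl group then enters as part of the carbon nucleophile rather than by a later alkylation. Alkylating an unsubstituted diketone would be the weaker design: the base needed for it also triggers aromatisation, and the required ring A benzylic halide, activated by ortho and para oxygen, ionises easily. The forward step needs a dianion that reacts at its ketone-side carbon and an acyl donor that does not quench it.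

**13 ⇒ 10 (through 12) + 11.** The bond between the future C7 and the future C6 is cut, giving a 3-arylpropanoic acid and the dienolate of a simple dioxinone. The forward step needs γ-selective C-acylation of that dienolate.

**10 ⇒ 6 + 7.** The bond between the bridge carbon and the future C5 is cut (Knoevenagel retron, with reduction and loss of one carboxyl). The bridge carbon is then an aldehyde carbon, and no ring A benzylic halide is needed. The forward reduction must not touch the aryl benzyl ether.

**6 ⇒ 5 ⇒ 4.** The A2 O–CH3 bond is cut, then A2–OH is traced back to a second benzyl ether. The two ring A oxygens are then identical in 4 and are told apart only by their position relative to the aldehyde. The forward debenzylation must be chelation-controlled.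

**4 ⇒ 2 (through 3) ⇒ 1.** The A1–CHO bond is cut (formylation of a symmetrical arene, whose two reactive positions are equivalent), then the O–CH3 bond of the methoxymethyl group. This leads to the symmetrical 1.

**15 ⇒ 14.** The amide C–N bond is cut, leading to the ester 14, which already contains the masked methyl ketone (C3, its methyl and C4).

## Other disconnections considered

**Alternative 1:** The cuts are C5–CH2 (bridge) and C4a–C4, with ring B taken whole from the aryl iodide A2. In the forward direction A2, the ring A benzylic bromide A3 and propyne A4 would be joined in a Catellani-type palladium relay. The sequence is oxidative addition at C–I, palladacycle formation at the one free ortho C–H (future C5), benzylation there, then alkynylation at the former C–I carbon to give A1. A 6-endo closure of the ester onto the alkyne would lead to 22, after which step 13 applies.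

- In its favour: it is highly convergent, two crowded bonds form in one operation, and only two steps follow the key step against four in the chosen plan. On this count it is the better.
- Equal point: the benzyl group can only go to the single free ortho C–H, so on regiochemistry at C5 it is the equal of the chosen plan.
- Against it here: the electrophile A3 is doubly activated by ortho and para oxygen. It can add to zerovalent palladium in competition with A2, or ionise. The C–H to be palladated lies beside a benzyloxy group. A4 can couple directly with A2 or A3. The closing lactonisation must go 6-endo and not 5-exo.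
- Step economy: A2 needs its own multistep synthesis with one benzyl and one methyl ether told apart, and A3 costs two steps from 6 where 10 costs one.
- Comparison: on structure both fix C5 unambiguously. On mechanism the chosen plan needs one base-mediated aldol with a single six-membered option, while the alternative needs four organometallic events to occur in order with a fragile electrophile. On step economy the alternative could be somewhat shorter if A2 were at hand and is probably similar once A2 is made.

**Alternative 2:** The cuts lie inside ring A. Read on the product A5, with A1 as the carbon bearing the carbonyl group, the bonds formed are A1–A2 and A5–A6. The A1–A6 bond is the former triple bond of the ynone A7 and A2–A3 lies within the diene A6, so neither of those is made. In the forward direction the unsubstituted terminus of A6 would add to the alkyne carbon β to the ketone of A7 and the acetal terminus to the α carbon. Loss of one methoxy group and of the silyl group would then give A5.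

- In its favour: ring A appears with A2–OMe and free A4–OH already differentiated. This is better than the chosen plan, which spends steps 1 to 4 on that task.
- Equal point: the regiochemistry follows from the polarity of both partners and is as predictable as the chain-length argument of the chosen key step.
- Against it here: it builds the easier ring. A5 has a diaryl ketone where the target has CH2, and that ketone is deactivated as a vinylogous acid by the para hydroxyl. The future C4a of A5 still carries hydrogen, between the ester and the aroyl group and meta to both ring B oxygens, so C4 and C3 would have to be introduced late at the least activated and most hindered site. A7 also needs a regioselective acylation of a benzoate.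
- Comparison: on structure it leaves the hard problems of ring B open, whereas the chosen plan solves them in one step. On mechanism the cycloaddition is robust. On step economy it is well behind.

**Alternative 3:** The cuts are C8a–C4a (Michael bond) and C7–C6 (Claisen bond). In the forward direction methyl acetoacetate A9 and the benzylated crotonate A10 would condense under alkoxide base to the dioxocyclohexanecarboxylate A8.

- In its favour: cheap reagents, no cryogenic dianion chemistry, and two ring bonds in one pot. On these points it is the better.
- Equal point: the benzyl group is on the future C5 by construction, and the C8a–C4a bond is the same one the chosen key step makes.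
- Against it here: A10 is an α-branched, β-substituted acrylate, a poor Michael acceptor that can also deconjugate under alkoxide. A8 is not aromatic, and its dehydrogenation to the orsellinate A11 needs an oxidant in the presence of ring A, whose A3 and A5 positions are readily halogenated or oxidised. In A11 the future C4 is only a methyl group, so C3 and its methyl must be added by lateral metalation and acylation, in competition with the doubly benzylic bridge CH2. The two hydroxyls of A11 still have to be differentiated.
- Comparison: on structure the chosen chain already contains every carbon of ring B and of the lactone, whereas A8 lacks C3 and its methyl. On mechanism both are carbonyl condensations, but the chosen one aromatises by loss of water without an oxidant. On step economy A10 needs about three steps from 6 and about six more are needed after A8, so the alternative is longer.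

Key step: step 9

Remark on starting materials: 1, 7, 11 and 14 are taken as catalogue compounds; 14 is the ethylene ketal of ethyl acetoacetate, so no ketalisation step is planned.

Remark on ring A: 3,5-dimethoxybenzyl alcohol is not a workable source of ring A, because it would leave two identical aryl methyl ethers with no way to free the A4 oxygen alone; the bis(benzyl) ether 1 is used and the two oxygens are told apart by chelation in step 3.

Remark on numbering: metal enolates, metal-bound tetrahedral adducts and phenoxides formed by deprotonation are treated as reactive forms of their parent compounds and carry no number.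

## Route

Step 1
Reactants: 1 3,5-bis(benzyloxy)benzyl alcohol
Product: 2 1,3-bis(benzyloxy)-5-(methoxymethyl)benzene
Conditions: NaH, MeI, THF, 0 °C to rt
Reagents that add atoms: iodomethane, CI
Why: Williamson ether synthesis on a primary benzylic alkoxide; the aryl benzyl ethers are inert to these conditions.

Step 2
Reactants: 2 1,3-bis(benzyloxy)-5-(methoxymethyl)benzene
Product: 4 2,4-bis(benzyloxy)-6-(methoxymethyl)benzaldehyde, via aryl iminium salt 3 (not isolated)
Conditions: POCl3, DMF, 0 °C to 70 °C; then ice-water
Reagents that add atoms: N,N-dimethylformamide, CN(C)C=O; water, O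
Why: Vilsmeier–Haack formylation; the two positions flanking the methoxymethyl group are equivalent and each is ortho to one and para to the other benzyloxy group, while the position between the two benzyloxy groups is the more hindered, as in formylation of 3,5-dialkoxytoluenes.

Step 3
Reactants: 4 2,4-bis(benzyloxy)-6-(methoxymethyl)benzaldehyde
Product: 5 4-(benzyloxy)-2-hydroxy-6-(methoxymethyl)benzaldehyde
Conditions: MgBr2·OEt2, toluene/Et2O, reflux; then 1 M HCl
Reagents that add atoms: none
Why: Chelation-controlled ether cleavage: magnesium bridges the aldehyde oxygen and the ortho benzyloxy oxygen in a six-membered chelate and bromide removes that benzyl group, while the para benzyl ether cannot chelate and the aliphatic methyl ether is a poorer leaving partner.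

Step 4
Reactants: 5 4-(benzyloxy)-2-hydroxy-6-(methoxymethyl)benzaldehyde
Product: 6 4-(benzyloxy)-2-methoxy-6-(methoxymethyl)benzaldehyde
Conditions: MeI, K2CO3, DMF, 40 °C
Reagents that add atoms: iodomethane, CI
Why: Williamson O-methylation of the only free phenol; carbonate in DMF should suffice to alkylate the hydrogen-bonded salicylaldehyde hydroxyl.

Step 5
Reactants: 6 4-(benzyloxy)-2-methoxy-6-(methoxymethyl)benzaldehyde; 7 Meldrum's acid (2,2-dimethyl-1,3-dioxane-4,6-dione)
Product: 10 3-[4-(benzyloxy)-2-methoxy-6-(methoxymethyl)phenyl]propanoic acid, via arylidene Meldrum's acid 8 (not isolated), via benzyl Meldrum's acid 9 (not isolated)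
Conditions: HCO2H/Et3N (5:2), 95–100 °C
Reagents that add atoms: none
Why: One-pot Knoevenagel condensation, formate transfer reduction of the strongly electrophilic alkylidene, and hydrolytic ring opening with loss of acetone and decarboxylation; no metal or hydrogen gas is present, so the aryl benzyl ether should survive.

Step 6
Reactants: 10 3-[4-(benzyloxy)-2-methoxy-6-(methoxymethyl)phenyl]propanoic acid; 11 2,2,6-trimethyl-4H-1,3-dioxin-4-one
Product: 13 6-{4-[4-(benzyloxy)-2-methoxy-6-(methoxymethyl)phenyl]-2-oxobutyl}-2,2-dimethyl-4H-1,3-dioxin-4-one, via acid chloride 12 (not isolated)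
Conditions: (COCl)2, cat. DMF, CH2Cl2, 0 °C to rt, evaporate; then add to 11 (2.2 equiv) and LiN(SiMe3)2 (2.2 equiv), THF, −78 °C; aq. NH4Cl
Reagents that add atoms: none
Why: Claisen-type γ-C-acylation of the lithium dienolate of 11 by an acid chloride, a standard entry to keto-dioxinones; the second equivalent of dienolate takes up the proton of the more acidic product, and both positions ortho to the side chain on ring A are blocked, so no indanone can form from 12.

Step 7
Reactants: 14 ethyl 2-(2-methyl-1,3-dioxolan-2-yl)acetate
Product: 15 N-methoxy-N-methyl-2-(2-methyl-1,3-dioxolan-2-yl)acetamide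
Conditions: MeNHOMe·HCl, iPrMgCl, THF, −20 °C to 0 °C
Reagents that add atoms: N,O-dimethylhydroxylamine hydrochloride, CNOC.Cl
Why: Weinreb amide formation by aminolysis of the ester with the chloromagnesium amide; the low temperature and the non-basic magnesium amide should avoid α-deprotonation and β-elimination of the ketal.

Step 8
Reactants: 13 6-{4-[4-(benzyloxy)-2-methoxy-6-(methoxymethyl)phenyl]-2-oxobutyl}-2,2-dimethyl-4H-1,3-dioxin-4-one; 15 N-methoxy-N-methyl-2-(2-methyl-1,3-dioxolan-2-yl)acetamide
Product: 16 6-{3-[4-(benzyloxy)-2-methoxy-6-(methoxymethyl)benzyl]-5-(2-methyl-1,3-dioxolan-2-yl)-2,4-dioxopentyl}-2,2-dimethyl-4H-1,3-dioxin-4-one (racemic)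
Conditions: LiN(iPr)2 (2.3 equiv), THF, −78 °C; then 15 (1.2 equiv), −78 °C to −40 °C; aq. NH4Cl
Reagents that add atoms: none
Why: Dianion C-acylation with a Weinreb amide: the first deprotonation occurs at the CH2 between dioxinone and ketone, the second at the ketone-side CH2, and this last-formed, most basic carbon attacks the amide, whose chelated tetrahedral adduct survives until work-up so that neither over-addition nor quenching of the dianion by the product occurs; the new centre is racemic and enolisable and is removed in step 9, and 16 is carried on without long contact with silica.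

Step 9
Reactants: 16 6-{3-[4-(benzyloxy)-2-methoxy-6-(methoxymethyl)benzyl]-5-(2-methyl-1,3-dioxolan-2-yl)-2,4-dioxopentyl}-2,2-dimethyl-4H-1,3-dioxin-4-one
Product: 18 6-[4-(benzyloxy)-2-methoxy-6-(methoxymethyl)benzyl]-7-hydroxy-2,2-dimethyl-5-[(2-methyl-1,3-dioxolan-2-yl)methyl]-4H-1,3-benzodioxin-4-one, via cyclic aldol adduct 17 (not isolated)
Conditions: Et3N (3 equiv), CH2Cl2, 0 °C to rt; then cold aq. citric acid wash (pH 4)
Reagents that add atoms: none
Why: Triethylamine removes a proton from the CH2 between the dioxinone and the first ketone, giving an extended dienolate whose α carbon (dioxinone C5, the future C8a) adds to the second chain ketone (the future C4a) to form 17. The ring closes in a 6-(enolexo)-exo-trig aldol, the only carbocycle formed. Base-mediated loss of water across C8a–C4a followed by enolisation of the remaining ring ketone (future C6) should give the aromatic ring of 18, and the gain in aromaticity makes the sequence irreversible. The closest known reaction type is the amine-mediated aldol aromatisation of 6-(2,4-dioxoalkyl)dioxinones to acetonide-protected resorcylates, including chains substituted on the carbon between the two ketones. No stereocentre is created, and the racemic methine of 16 becomes the sp2 carbon C5. The selectivity needed is chemoselectivity among four carbonyl groups: the terminal ketone is a ketal and can act neither as electrophile nor as enolate, and every other carbon–carbon closure would need a four-membered ring. O-cyclisation to a pyranone and β-elimination of the ketal are limited by the weak base and low temperature, and the buffered acidic wash is chosen so that the ketal survives. The benzyl group ends at C5 because it was on the chain carbon between the two ketones.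

Step 10
Reactants: 18 6-[4-(benzyloxy)-2-methoxy-6-(methoxymethyl)benzyl]-7-hydroxy-2,2-dimethyl-5-[(2-methyl-1,3-dioxolan-2-yl)methyl]-4H-1,3-benzodioxin-4-one
Product: 19 7-(benzyloxy)-6-[4-(benzyloxy)-2-methoxy-6-(methoxymethyl)benzyl]-2,2-dimethyl-5-[(2-methyl-1,3-dioxolan-2-yl)methyl]-4H-1,3-benzodioxin-4-one
Conditions: BnBr, K2CO3, DMF, rt
Reagents that add atoms: benzyl bromide, BrCc1ccccc1
Why: Williamson benzylation of the only free phenol; the benzodioxinone and the ketal are stable to anhydrous carbonate.

Step 11
Reactants: 19 7-(benzyloxy)-6-[4-(benzyloxy)-2-methoxy-6-(methoxymethyl)benzyl]-2,2-dimethyl-5-[(2-methyl-1,3-dioxolan-2-yl)methyl]-4H-1,3-benzodioxin-4-one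
Product: 21 6-(benzyloxy)-5-[4-(benzyloxy)-2-methoxy-6-(methoxymethyl)benzyl]-8-hydroxy-3-methyl-1H-isochromen-1-one, via keto benzodioxinone 20 (not isolated)
Conditions: TFA, H2O (5 equiv), CH2Cl2, 0 °C to 40 °C
Reagents that add atoms: water, O
Why: Acid hydrolysis of the dioxolane gives the aryl acetone 20, whose arene-conjugated enol attacks the neighbouring acylal carbonyl through oxygen (enol lactonisation by transacylation, six-membered ring); the expelled hemiketal loses acetone and frees the C8 hydroxyl. Acid rather than base is used so that the methyl-side enolate cannot C-acylate to a naphthalenediol, and A6 is meta to both ring A oxygens, so its methyl ether should not ionise.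

Step 12
Reactants: 21 6-(benzyloxy)-5-[4-(benzyloxy)-2-methoxy-6-(methoxymethyl)benzyl]-8-hydroxy-3-methyl-1H-isochromen-1-one
Product: 22 6-(benzyloxy)-5-[4-(benzyloxy)-2-methoxy-6-(methoxymethyl)benzyl]-8-methoxy-3-methyl-1H-isochromen-1-one
Conditions: MeI, K2CO3, DMF, 50 °C
Reagents that add atoms: iodomethane, CI
Why: Williamson O-methylation of the only free hydroxyl; warming in a polar solvent should overcome its hydrogen bond to the lactone carbonyl, and anhydrous carbonate should not open the enol lactone.

Step 13
Reactants: 22 6-(benzyloxy)-5-[4-(benzyloxy)-2-methoxy-6-(methoxymethyl)benzyl]-8-methoxy-3-methyl-1H-isochromen-1-one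
Product: 23 6-hydroxy-5-[4-hydroxy-2-methoxy-6-(methoxymethyl)benzyl]-8-methoxy-3-methyl-1H-isochromen-1-one (target)
Conditions: H2 (1 atm), 10% Pd/C (palladium on carbon), EtOAc, rt, stopped after uptake of 2 equiv
Reagents that add atoms: none
Why: Catalytic hydrogenolysis of two aryl benzyl ethers, which should be faster than reduction of the conjugated, trisubstituted C3=C4 enol-lactone bond and than cleavage of the benzylic methyl ether on the non-activated A6 position.

## Compound list

1 | 3,5-bis(benzyloxy)benzyl alcohol | OCc1cc(OCc2ccccc2)cc(OCc2ccccc2)c1 | starting material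
2 | 1,3-bis(benzyloxy)-5-(methoxymethyl)benzene | COCc1cc(OCc2ccccc2)cc(OCc2ccccc2)c1 | intermediate
3 | {[2,4-bis(benzyloxy)-6-(methoxymethyl)phenyl]methylidene}dimethylammonium dichlorophosphate | C[N+](C)=Cc1c(COC)cc(OCc2ccccc2)cc1OCc1ccccc1.[O-]P(=O)(Cl)Cl | intermediate (not isolated)
4 | 2,4-bis(benzyloxy)-6-(methoxymethyl)benzaldehyde | O=Cc1c(COC)cc(OCc2ccccc2)cc1OCc1ccccc1 | intermediate
5 | 4-(benzyloxy)-2-hydroxy-6-(methoxymethyl)benzaldehyde | O=Cc1c(COC)cc(OCc2ccccc2)cc1O | intermediate
6 | 4-(benzyloxy)-2-methoxy-6-(methoxymethyl)benzaldehyde | O=Cc1c(COC)cc(OCc2ccccc2)cc1OC | intermediate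
7 | Meldrum's acid (2,2-dimethyl-1,3-dioxane-4,6-dione) | CC1(C)OC(=O)CC(=O)O1 | starting material
8 | 5-{[4-(benzyloxy)-2-methoxy-6-(methoxymethyl)phenyl]methylidene}-2,2-dimethyl-1,3-dioxane-4,6-dione | CC1(C)OC(=O)C(=Cc2c(COC)cc(OCc3ccccc3)cc2OC)C(=O)O1 | intermediate (not isolated)
9 | 5-[4-(benzyloxy)-2-methoxy-6-(methoxymethyl)benzyl]-2,2-dimethyl-1,3-dioxane-4,6-dione | CC1(C)OC(=O)C(Cc2c(COC)cc(OCc3ccccc3)cc2OC)C(=O)O1 | intermediate (not isolated)
10 | 3-[4-(benzyloxy)-2-methoxy-6-(methoxymethyl)phenyl]propanoic acid | OC(=O)CCc1c(COC)cc(OCc2ccccc2)cc1OC | intermediate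
11 | 2,2,6-trimethyl-4H-1,3-dioxin-4-one | CC1=CC(=O)OC(C)(C)O1 | starting material
12 | 3-[4-(benzyloxy)-2-methoxy-6-(methoxymethyl)phenyl]propanoyl chloride | ClC(=O)CCc1c(COC)cc(OCc2ccccc2)cc1OC | intermediate (not isolated)
13 | 6-{4-[4-(benzyloxy)-2-methoxy-6-(methoxymethyl)phenyl]-2-oxobutyl}-2,2-dimethyl-4H-1,3-dioxin-4-one | CC1(C)OC(=O)C=C(CC(=O)CCc2c(COC)cc(OCc3ccccc3)cc2OC)O1 | intermediate
14 | ethyl 2-(2-methyl-1,3-dioxolan-2-yl)acetate | CCOC(=O)CC1(C)OCCO1 | starting material
15 | N-methoxy-N-methyl-2-(2-methyl-1,3-dioxolan-2-yl)acetamide | CON(C)C(=O)CC1(C)OCCO1 | intermediate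
16 | 6-{3-[4-(benzyloxy)-2-methoxy-6-(methoxymethyl)benzyl]-5-(2-methyl-1,3-dioxolan-2-yl)-2,4-dioxopentyl}-2,2-dimethyl-4H-1,3-dioxin-4-one (racemic, enolisable centre) | CC1(C)OC(=O)C=C(O1)CC(=O)C(Cc1c(COC)cc(OCc2ccccc2)cc1OC)C(=O)CC1(C)OCCO1 | intermediate
17 | 6-[4-(benzyloxy)-2-methoxy-6-(methoxymethyl)benzyl]-5-hydroxy-2,2-dimethyl-5-[(2-methyl-1,3-dioxolan-2-yl)methyl]-4a,5-dihydro-4H-1,3-benzodioxine-4,7(6H)-dione (mixture of diastereomers) | CC1(C)OC(=O)C2C(O1)=CC(=O)C(Cc3c(COC)cc(OCc4ccccc4)cc3OC)C2(O)CC5(C)OCCO5 | intermediate (not isolated)
18 | 6-[4-(benzyloxy)-2-methoxy-6-(methoxymethyl)benzyl]-7-hydroxy-2,2-dimethyl-5-[(2-methyl-1,3-dioxolan-2-yl)methyl]-4H-1,3-benzodioxin-4-one | CC1(C)OC(=O)c2c(O1)cc(O)c(Cc3c(COC)cc(OCc4ccccc4)cc3OC)c2CC1(C)OCCO1 | intermediate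
19 | 7-(benzyloxy)-6-[4-(benzyloxy)-2-methoxy-6-(methoxymethyl)benzyl]-2,2-dimethyl-5-[(2-methyl-1,3-dioxolan-2-yl)methyl]-4H-1,3-benzodioxin-4-one | CC1(C)OC(=O)c2c(O1)cc(OCc3ccccc3)c(Cc3c(COC)cc(OCc4ccccc4)cc3OC)c2CC1(C)OCCO1 | intermediate
20 | 7-(benzyloxy)-6-[4-(benzyloxy)-2-methoxy-6-(methoxymethyl)benzyl]-2,2-dimethyl-5-(2-oxopropyl)-4H-1,3-benzodioxin-4-one | CC(=O)Cc1c(Cc2c(COC)cc(OCc3ccccc3)cc2OC)c(OCc2ccccc2)cc2OC(C)(C)OC(=O)c12 | intermediate (not isolated)
21 | 6-(benzyloxy)-5-[4-(benzyloxy)-2-methoxy-6-(methoxymethyl)benzyl]-8-hydroxy-3-methyl-1H-isochromen-1-one | Cc1cc2c(Cc3c(COC)cc(OCc4ccccc4)cc3OC)c(OCc3ccccc3)cc(O)c2c(=O)o1 | intermediate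
22 | 6-(benzyloxy)-5-[4-(benzyloxy)-2-methoxy-6-(methoxymethyl)benzyl]-8-methoxy-3-methyl-1H-isochromen-1-one | Cc1cc2c(Cc3c(COC)cc(OCc4ccccc4)cc3OC)c(OCc3ccccc3)cc(OC)c2c(=O)o1 | intermediate
23 | 6-hydroxy-5-[4-hydroxy-2-methoxy-6-(methoxymethyl)benzyl]-8-methoxy-3-methyl-1H-isochromen-1-one | COCc1cc(O)cc(OC)c1Cc1c(O)cc(OC)c2c(=O)oc(C)cc12 | target

## Step count and risks

Total step count: 13. Longest linear sequence: 12 (steps 1 to 6, then 8 to 13); step 7 is the only side branch.

**Step 9 (key step).** The bulky arylmethyl group on the carbon between the two ketones may slow the aldol enough for other processes to compete: retro-Claisen cleavage of the 1,3-diketone, O-cyclisation to a pyranone, or base-induced β-elimination that opens the ketal. The fallback keeps the same C8a–C4a bond but changes the nucleophile. It sets out from 16, which is heated in toluene with methanol (110 °C, sealed) so that the dioxinone loses acetone and is replaced by a methyl β-keto ester, methyl 6-[4-(benzyloxy)-2-methoxy-6-(methoxymethyl)benzyl]-8-(2-methyl-1,3-dioxolan-2-yl)-3,5,7-trioxooctanoate F1. Its doubly activated C2 methylene is far more acidic than the dioxinone α carbon and should close onto the C7 ketone, on standing or with a trace of Cs2CO3, to methyl 3-[4-(benzyloxy)-2-methoxy-6-(methoxymethyl)benzyl]-4,6-dihydroxy-2-[(2-methyl-1,3-dioxolan-2-yl)methyl]benzoate F2. BnBr and K2CO3 in acetone should alkylate only the hydroxyl para to the ester, since the ortho one is hydrogen-bonded, giving methyl 4-(benzyloxy)-3-[4-(benzyloxy)-2-methoxy-6-(methoxymethyl)benzyl]-6-hydroxy-2-[(2-methyl-1,3-dioxolan-2-yl)methyl]benzoate F3. Aqueous TFA then unmasks the ketone and the enol lactonises onto the methyl ester, and the route is rejoined at 21.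

**Step 8.** The dianion may act as a base toward the α-CH2 of 15 instead of adding to it, after which the ketal can open by β-elimination; addition at a secondary carbanion may also be incomplete. The fallback replaces the Claisen-type acylation by aldol addition and oxidation. It sets out from 13 and 15: 15 is reduced with iBu2AlH at −78 °C to 2-(2-methyl-1,3-dioxolan-2-yl)acetaldehyde F4. The same dianion of 13 adds to F4 at −78 °C to give 6-{3-[4-(benzyloxy)-2-methoxy-6-(methoxymethyl)benzyl]-4-hydroxy-5-(2-methyl-1,3-dioxolan-2-yl)-2-oxopentyl}-2,2-dimethyl-4H-1,3-dioxin-4-one F5. Dess–Martin oxidation of the β-hydroxy ketone returns to the route at 16.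

**Step 11.** Ketal hydrolysis may proceed while the acylal carbonyl resists attack by the enol, so that the reaction stalls at the ketone stage; prolonged acid could then begin to cleave benzyl ethers. The fallback opens the benzodioxinone first, under base. It sets out from 19: KOH in aqueous DMSO (80 °C) hydrolyses the acetonide ester with loss of acetone and, after careful acidification, gives 4-(benzyloxy)-3-[4-(benzyloxy)-2-methoxy-6-(methoxymethyl)benzyl]-6-hydroxy-2-[(2-methyl-1,3-dioxolan-2-yl)methyl]benzoic acid F6. Brief treatment with aqueous TFA at rt unmasks the ketone, and the keto acid should close through its lactol and dehydrate, returning to the route at 21.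

**Step 13.** Hydrogen may add to C3=C4 or cleave the benzylic methyl ether before both benzyl ethers are gone. The fallback uses acidolysis instead of hydrogenolysis. It sets out from 22: TFA with pentamethylbenzene as cation scavenger at rt removes both benzyl groups without touching aryl methyl ethers, the alkene or the lactone, and arrives directly at 23; this fallback makes no new compound (F0).

**Step 3.** Site selectivity may be lost, with both benzyl ethers cleaved or the methoxymethyl ether attacked by bromide. The fallback replaces selective dealkylation by selective alkylation. It sets out from 4: hydrogenolysis (H2, 10% Pd/C, EtOAc) removes both benzyl groups to give 2,4-dihydroxy-6-(methoxymethyl)benzaldehyde F7. BnBr with KHCO3 in MeCN should then alkylate only the 4-hydroxyl, since the 2-hydroxyl is hydrogen-bonded to the aldehyde, returning to the route at 5.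

## Further compounds

F1 | step 9 | methyl 6-[4-(benzyloxy)-2-methoxy-6-(methoxymethyl)benzyl]-8-(2-methyl-1,3-dioxolan-2-yl)-3,5,7-trioxooctanoate (racemic) | COC(=O)CC(=O)CC(=O)C(Cc1c(COC)cc(OCc2ccccc2)cc1OC)C(=O)CC1(C)OCCO1
F2 | step 9 | methyl 3-[4-(benzyloxy)-2-methoxy-6-(methoxymethyl)benzyl]-4,6-dihydroxy-2-[(2-methyl-1,3-dioxolan-2-yl)methyl]benzoate | COC(=O)c1c(O)cc(O)c(Cc2c(COC)cc(OCc3ccccc3)cc2OC)c1CC1(C)OCCO1
F3 | step 9 | methyl 4-(benzyloxy)-3-[4-(benzyloxy)-2-methoxy-6-(methoxymethyl)benzyl]-6-hydroxy-2-[(2-methyl-1,3-dioxolan-2-yl)methyl]benzoate | COC(=O)c1c(O)cc(OCc2ccccc2)c(Cc2c(COC)cc(OCc3ccccc3)cc2OC)c1CC1(C)OCCO1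
F4 | step 8 | 2-(2-methyl-1,3-dioxolan-2-yl)acetaldehyde | CC1(CC=O)OCCO1
F5 | step 8 | 6-{3-[4-(benzyloxy)-2-methoxy-6-(methoxymethyl)benzyl]-4-hydroxy-5-(2-methyl-1,3-dioxolan-2-yl)-2-oxopentyl}-2,2-dimethyl-4H-1,3-dioxin-4-one (mixture of diastereomers) | CC1(C)OC(=O)C=C(O1)CC(=O)C(Cc1c(COC)cc(OCc2ccccc2)cc1OC)C(O)CC1(C)OCCO1
F6 | step 11 | 4-(benzyloxy)-3-[4-(benzyloxy)-2-methoxy-6-(methoxymethyl)benzyl]-6-hydroxy-2-[(2-methyl-1,3-dioxolan-2-yl)methyl]benzoic acid | OC(=O)c1c(O)cc(OCc2ccccc2)c(Cc2c(COC)cc(OCc3ccccc3)cc2OC)c1CC1(C)OCCO1
F0 | step 13 | none | none
F7 | step 3 | 2,4-dihydroxy-6-(methoxymethyl)benzaldehyde | COCc1cc(O)cc(O)c1C=O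
A1 | alternative 1 | methyl 4-(benzyloxy)-3-[4-(benzyloxy)-2-methoxy-6-(methoxymethyl)benzyl]-6-methoxy-2-(prop-1-yn-1-yl)benzoate | CC#Cc1c(Cc2c(COC)cc(OCc3ccccc3)cc2OC)c(OCc2ccccc2)cc(OC)c1C(=O)OC
A2 | alternative 1 | methyl 4-(benzyloxy)-2-iodo-6-methoxybenzoate | COC(=O)c1c(I)cc(OCc2ccccc2)cc1OC
A3 | alternative 1 | 5-(benzyloxy)-2-(bromomethyl)-1-methoxy-3-(methoxymethyl)benzene | COCc1cc(OCc2ccccc2)cc(OC)c1CBr
A4 | alternative 1 | propyne | CC#C
A5 | alternative 2 | methyl 4-(benzyloxy)-5-[4-hydroxy-2-methoxy-6-(methoxymethyl)benzoyl]-2-methoxybenzoate | COCc1cc(O)cc(OC)c1C(=O)c1cc(C(=O)OC)c(OC)cc1OCc1ccccc1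
A6 | alternative 2 | 1,1-dimethoxy-3-(trimethylsilyloxy)buta-1,3-diene | COC(OC)=CC(=C)O[Si](C)(C)C
A7 | alternative 2 | methyl 4-(benzyloxy)-2-methoxy-5-(4-methoxybut-2-ynoyl)benzoate | COCC#CC(=O)c1cc(C(=O)OC)c(OC)cc1OCc1ccccc1
A8 | alternative 3 | methyl 3-[4-(benzyloxy)-2-methoxy-6-(methoxymethyl)benzyl]-2-methyl-4,6-dioxocyclohexane-1-carboxylate (mixture of diastereomers) | COC(=O)C1C(C)C(Cc2c(COC)cc(OCc3ccccc3)cc2OC)C(=O)CC1=O
A9 | alternative 3 | methyl acetoacetate | COC(=O)CC(C)=O
A10 | alternative 3 | methyl (E)-2-[4-(benzyloxy)-2-methoxy-6-(methoxymethyl)benzyl]but-2-enoate | C/C=C(\Cc1c(COC)cc(OCc2ccccc2)cc1OC)C(=O)OC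
A11 | alternative 3 | methyl 3-[4-(benzyloxy)-2-methoxy-6-(methoxymethyl)benzyl]-4,6-dihydroxy-2-methylbenzoate | COC(=O)c1c(O)cc(O)c(Cc2c(COC)cc(OCc3ccccc3)cc2OC)c1C
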